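**Plan**

1. Retrosynthesis: the eight O-benzyl groups are removed last. In ring C of the flavanone unit (O1, C2, C3, C4, C4a, C8a) C2 is joined to C4, so that ring C derives from the five-membered ring (O1, C2, C4, C4a, C8a) of a cyclopropane-fused benzofuranol with C3 as the bridging CH2.
2. That cyclopropane comes from CH2 transfer to a 2-aryl-3-silyloxybenzofuran. Its benzofuranone is cut at C4–C4a (Friedel–Crafts) and at O1–C2 and C2–C4 (aldehyde + CHCl3 + 3,5-bis(benzyloxy)phenol). The C2'–C8'' biaryl bond is cut by Suzuki coupling into 8-borylated perbenzyl luteolin and 2-bromo-3,4-bis(benzyloxy)benzaldehyde.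
3. Forward: the luteolin rings are carried intact; the biaryl is made first, then the five-membered O-ring of the second unit, then the cyclopropane, then its enlargement to six-membered ring C, then debenzylation.
4. Enabling feature: C2 is benzylic (ring B), bears O1 and lies 1,3 to the C4 carbonyl, so it is the homoenolate carbon of the C4 ketone. In the bicyclic cyclopropanol the C2–C4 bond is therefore the one that breaks.
5. Stereochemistry: C2 is the only stereocentre. It is set as C1a of the cyclopropane by ligand-controlled Simmons–Smith methylenation and transferred with inversion in the ring enlargement.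

Key step: step 11

Remark: the C2'–C8'' axis carries four ortho substituents and is not defined in the target structure; from the biaryl aldehyde onward every compound is taken as a mixture of the two axial forms, only C2 is controlled, and the axial forms of the protected or free target would be separated by chromatography if one of them is wanted.

Remark: inversion at the protonated carbon is assumed for the base-induced cyclopropanol opening, as in 2-arylcyclopropanols in protic media; were retention found, the ligand antipode in step 10 would supply the (1aS,6bS)-cyclopropane, which then leads to the same (2S) product.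

Ar = 3,4-bis(benzyloxy)-2-{5,7-bis(benzyloxy)-2-[3,4-bis(benzyloxy)phenyl]-4-oxo-4H-chromen-8-yl}phenyl.

**Route**

Step 1
Reactants: 1 luteolin
Product: 2 5,7-bis(benzyloxy)-2-[3,4-bis(benzyloxy)phenyl]-4H-chromen-4-one
Conditions: BnBr (6 equiv), K2CO3, DMF, 80 °C
Reagents that add atoms: benzyl bromide, BrCc1ccccc1
Why: Williamson etherification of all four phenols, the chelated 5-OH needing the excess reagent and heat.

Step 2
Reactants: 2 tetra-O-benzylluteolin
Product: 3 5,7-bis(benzyloxy)-2-[3,4-bis(benzyloxy)phenyl]-8-iodo-4H-chromen-4-one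
Conditions: NIS (1.1 equiv), CF3CO2H (0.2 equiv), CH2Cl2/MeCN, 0 °C → rt
Reagents that add atoms: N-iodosuccinimide, O=C1CCC(=O)N1I
Why: Electrophilic aromatic iodination of the phloroglucinol-type ring A, where in fully O-alkylated 5,7-dioxygenated flavones C8 (ortho to O1 and 7-OBn, para to 5-OBn) is expected to react in preference to C6, which lies between two alkoxy groups.

Step 3
Reactants: 3 8-iodo-tetra-O-benzylluteolin
Product: 4 5,7-bis(benzyloxy)-2-[3,4-bis(benzyloxy)phenyl]-8-(4,4,5,5-tetramethyl-1,3,2-dioxaborolan-2-yl)-4H-chromen-4-one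
Conditions: B2pin2 (1.5 equiv), PdCl2(dppf) (5 mol %), KOAc, 1,4-dioxane, 90 °C
Reagents that add atoms: bis(pinacolato)diboron, CC1(C)OB(OC1(C)C)B1OC(C)(C)C(C)(C)O1
Why: Miyaura borylation (oxidative addition of the aryl iodide, acetate-assisted transmetalation with the diboron, reductive elimination) makes ring A the nucleophilic coupling partner.

Step 4
Reactants: 5 2-bromo-3-hydroxy-4-methoxybenzaldehyde (2-bromoisovanillin)
Product: 6 2-bromo-3,4-dihydroxybenzaldehyde
Conditions: BBr3 (2.5 equiv), CH2Cl2, −78 °C → rt; then H2O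
Reagents that add atoms: none
Why: Lewis-acid cleavage of the aryl methyl ether by BBr3 frees the catechol so that both oxygens can carry hydrogenolysable groups.

Step 5
Reactants: 6 2-bromo-3,4-dihydroxybenzaldehyde
Product: 7 3,4-bis(benzyloxy)-2-bromobenzaldehyde
Conditions: BnBr (2.4 equiv), K2CO3, DMF, 50 °C
Reagents that add atoms: benzyl bromide, BrCc1ccccc1
Why: Williamson etherification of the two catechol hydroxyls.

Step 6
Reactants: 4 luteolin 8-boronate; 7 3,4-bis(benzyloxy)-2-bromobenzaldehyde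
Product: 8 biaryl aldehyde Ar–CHO
Conditions: Pd(OAc)2 (5 mol %), SPhos (10 mol %), K3PO4 (3 equiv), toluene/H2O (10:1), 100 °C
Reagents that add atoms: none
Why: Suzuki–Miyaura coupling in which the ortho-formyl group speeds oxidative addition of the bromide and the bulky electron-rich biarylphosphine promotes transmetalation and reductive elimination to the biaryl with four ortho substituents.

Step 7
Reactants: 8 biaryl aldehyde Ar–CHO; 9 3,5-bis(benzyloxy)phenol
Product: 13 2-Ar-2-[3,5-bis(benzyloxy)phenoxy]acetic acid (racemic), via trichloromethyl carbinol 10 (not isolated), via gem-dichlorooxirane 11 (not isolated), via acyl chloride 12 (not isolated)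
Conditions: CHCl3, DBU (1.5 equiv), 0 °C → rt, evaporate; then 9 (2 equiv), powdered NaOH (6 equiv), DME/H2O, 0 °C → rt; then aq HCl
Reagents that add atoms: chloroform, ClC(Cl)Cl; sodium hydroxide, [Na+].[OH-]
Why: Jocic–Reeve reaction, in which trichloromethanide adds to the aldehyde, the carbinol closes to the gem-dichlorooxirane, the phenoxide of 9 opens it at the benzylic carbon and the acyl chloride is hydrolysed, so that C2, O1 and the future C4 are joined in one operation (the racemic centre is erased in step 9).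

Step 8
Reactants: 13 2-Ar-2-[3,5-bis(benzyloxy)phenoxy]acetic acid
Product: 15 2-Ar-4,6-bis(benzyloxy)benzofuran-3(2H)-one (racemic at C2), via mixed trifluoroacetic anhydride 14 (not isolated)
Conditions: (CF3CO)2O (2 equiv), CH2Cl2, 0 °C → rt; then aq NaHCO3; product kept under argon and used at once
Reagents that add atoms: none
Why: Intramolecular Friedel–Crafts acylation through the mixed anhydride, where the two positions ortho to the ether oxygen of the symmetric 3,5-bis(benzyloxy)phenoxy ring are equivalent and each is para to a benzyloxy group, so only the 4,6-dioxygenated benzofuran-3(2H)-one can form.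

Step 9
Reactants: 15 2-Ar-4,6-bis(benzyloxy)benzofuran-3(2H)-one
Product: 16 2-Ar-4,6-bis(benzyloxy)-3-(triethylsilyloxy)benzofuran
Conditions: Et3SiOTf (1.3 equiv), Et3N (2 equiv), CH2Cl2, 0 °C
Reagents that add atoms: triethylsilyl trifluoromethanesulfonate, CC[Si](CC)(CC)OS(=O)(=O)C(F)(F)F
Why: Soft enolisation and O-silylation of the 2-aryl ketone give the aromatic 3-silyloxybenzofuran, which removes the labile C2 centre and provides the electron-rich O1–C=C–OSi double bond for methylene transfer.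

Step 10
Reactants: 16 2-Ar-4,6-bis(benzyloxy)-3-(triethylsilyloxy)benzofuran
Product: 17 (1aR,6bR)-1a-Ar-4,6-bis(benzyloxy)-6b-(triethylsilyloxy)-1a,6b-dihydro-1H-cyclopropa[b]benzofuran
Conditions: Et2Zn (2.5 equiv), CH2I2 (5 equiv), N-Boc-Val-Pro-OMe (0.25 equiv; the enantiomer, L,L or D,D, that gives 1aR,6bR), ethyl methoxyacetate (1 equiv), CH2Cl2, −20 °C → rt; pyridine, aq NaHCO3 quench
Reagents that add atoms: diiodomethane, ICI
Why: Asymmetric Simmons–Smith cyclopropanation of a silyl enol ether with a dipeptide-ligated zinc carbenoid, in which concerted syn delivery of CH2 to one face creates C1a and C6b together with a cis ring fusion, the ligand selecting the face that gives (1aR,6bR).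

Step 11
Reactants: 17 (1aR,6bR)-silyloxycyclopropane
Product: 19 (2S)-2-Ar-5,7-bis(benzyloxy)chroman-4-one (octa-O-benzyl ether of the target), via cyclopropanol 18 (not isolated)
Conditions: Bu4NF/AcOH (1:1, 1.2 equiv), THF, 0 °C; then MeOH, K2CO3 (0.2 equiv), −20 °C → 0 °C; AcOH quench
Reagents that add atoms: none
Why: Proposed new method: fluoride removes the silyl group and the alkoxide of 18 pushes its electrons into a carbonyl while the bond C1a–C6b shared by the three- and five-membered rings breaks and methanol protonates C1a, so that the five-membered O-ring becomes six-membered ring C with C6b as C4=O, the cyclopropane CH2 as C3 and C1a as C2. The closest known reaction type is the base-catalysed homoketonisation of 2-arylcyclopropanols, which cleaves toward the benzylic carbon with inversion, together with the one-carbon ring enlargement of cyclic ketones through their siloxycyclopropanes. Ring C is not closed by a new bond: it arises by fragmentation of the zero-bridge bond of the 2-oxabicyclo[3.1.0]hexane, a ring enlargement by one carbon. The C2 centre is controlled by the configuration of C1a set in step 10 and is transferred with inversion by backside protonation, (1aR,6bR) giving (2S). The step needs cleavage of the internal bond and not of C6b–C1, which would give a 2-methylbenzofuranone; the ring B aryl group and O1 on C1a stabilise the developing carbanion there against a primary one at C1, and the bicyclic strain is released only by the internal cleavage. It also needs the product to keep its configuration, which the catalytic weak base, methanol as proton source and the low temperature secure against retro-oxa-Michael opening of the flavanone.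

Step 12
Reactants: 19 (2S)-octa-O-benzyl ether
Product: 20 (2S)-2-{3,4-dihydroxy-2-[5,7-dihydroxy-2-(3,4-dihydroxyphenyl)-4-oxo-4H-chromen-8-yl]phenyl}-5,7-dihydroxychroman-4-one (target)
Conditions: H2 (1 atm), 10% Pd/C, THF/MeOH, rt
Reagents that add atoms: none
Why: Catalytic hydrogenolysis of the eight benzyl ethers under neutral conditions, which should spare the flavone double bond, both ketones and the C2 centre that acid or base could racemise.

**Compound list**

1 | luteolin (5,7,3',4'-tetrahydroxyflavone) | O=c1cc(-c2ccc(O)c(O)c2)oc2cc(O)cc(O)c12 | starting material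
2 | 5,7-bis(benzyloxy)-2-[3,4-bis(benzyloxy)phenyl]-4H-chromen-4-one | O=c1cc(-c2ccc(OCc3ccccc3)c(OCc3ccccc3)c2)oc2cc(OCc3ccccc3)cc(OCc3ccccc3)c12 | intermediate
3 | 5,7-bis(benzyloxy)-2-[3,4-bis(benzyloxy)phenyl]-8-iodo-4H-chromen-4-one | O=c1cc(-c2ccc(OCc3ccccc3)c(OCc3ccccc3)c2)oc2c(I)c(OCc3ccccc3)cc(OCc3ccccc3)c12 | intermediate
4 | 5,7-bis(benzyloxy)-2-[3,4-bis(benzyloxy)phenyl]-8-(4,4,5,5-tetramethyl-1,3,2-dioxaborolan-2-yl)-4H-chromen-4-one | O=c1cc(-c2ccc(OCc3ccccc3)c(OCc3ccccc3)c2)oc2c(B3OC(C)(C)C(C)(C)O3)c(OCc3ccccc3)cc(OCc3ccccc3)c12 | intermediate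
5 | 2-bromo-3-hydroxy-4-methoxybenzaldehyde (2-bromoisovanillin) | COc1ccc(C=O)c(Br)c1O | starting material
6 | 2-bromo-3,4-dihydroxybenzaldehyde | O=Cc1ccc(O)c(O)c1Br | intermediate
7 | 3,4-bis(benzyloxy)-2-bromobenzaldehyde | O=Cc1ccc(OCc2ccccc2)c(OCc2ccccc2)c1Br | intermediate
8 | 3,4-bis(benzyloxy)-2-{5,7-bis(benzyloxy)-2-[3,4-bis(benzyloxy)phenyl]-4-oxo-4H-chromen-8-yl}benzaldehyde (Ar–CHO) | O=Cc1ccc(OCc2ccccc2)c(OCc2ccccc2)c1-c1c(OCc2ccccc2)cc(OCc2ccccc2)c2c(=O)cc(-c3ccc(OCc4ccccc4)c(OCc4ccccc4)c3)oc12 | intermediate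
9 | 3,5-bis(benzyloxy)phenol | Oc1cc(OCc2ccccc2)cc(OCc2ccccc2)c1 | starting material
10 | 1-Ar-2,2,2-trichloroethanol (racemic) | OC(c1ccc(OCc2ccccc2)c(OCc2ccccc2)c1-c1c(OCc2ccccc2)cc(OCc2ccccc2)c2c(=O)cc(-c3ccc(OCc4ccccc4)c(OCc4ccccc4)c3)oc12)C(Cl)(Cl)Cl | intermediate
11 | 3-Ar-2,2-dichlorooxirane (racemic) | ClC5(Cl)OC5c1ccc(OCc2ccccc2)c(OCc2ccccc2)c1-c1c(OCc2ccccc2)cc(OCc2ccccc2)c2c(=O)cc(-c3ccc(OCc4ccccc4)c(OCc4ccccc4)c3)oc12 | intermediate
12 | 2-Ar-2-[3,5-bis(benzyloxy)phenoxy]acetyl chloride (racemic) | O=C(Cl)C(Oc5cc(OCc6ccccc6)cc(OCc6ccccc6)c5)c1ccc(OCc2ccccc2)c(OCc2ccccc2)c1-c1c(OCc2ccccc2)cc(OCc2ccccc2)c2c(=O)cc(-c3ccc(OCc4ccccc4)c(OCc4ccccc4)c3)oc12 | intermediate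
13 | 2-Ar-2-[3,5-bis(benzyloxy)phenoxy]acetic acid (racemic) | OC(=O)C(Oc5cc(OCc6ccccc6)cc(OCc6ccccc6)c5)c1ccc(OCc2ccccc2)c(OCc2ccccc2)c1-c1c(OCc2ccccc2)cc(OCc2ccccc2)c2c(=O)cc(-c3ccc(OCc4ccccc4)c(OCc4ccccc4)c3)oc12 | intermediate
14 | mixed anhydride of 13 with trifluoroacetic acid | O=C(OC(=O)C(F)(F)F)C(Oc5cc(OCc6ccccc6)cc(OCc6ccccc6)c5)c1ccc(OCc2ccccc2)c(OCc2ccccc2)c1-c1c(OCc2ccccc2)cc(OCc2ccccc2)c2c(=O)cc(-c3ccc(OCc4ccccc4)c(OCc4ccccc4)c3)oc12 | intermediate
15 | 2-Ar-4,6-bis(benzyloxy)benzofuran-3(2H)-one (racemic at C2) | O=C5C(c1ccc(OCc2ccccc2)c(OCc2ccccc2)c1-c1c(OCc2ccccc2)cc(OCc2ccccc2)c2c(=O)cc(-c3ccc(OCc4ccccc4)c(OCc4ccccc4)c3)oc12)Oc6cc(OCc7ccccc7)cc(OCc7ccccc7)c65 | intermediate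
16 | 2-Ar-4,6-bis(benzyloxy)-3-(triethylsilyloxy)benzofuran | CC[Si](CC)(CC)Oc5c(-c1ccc(OCc2ccccc2)c(OCc2ccccc2)c1-c1c(OCc2ccccc2)cc(OCc2ccccc2)c2c(=O)cc(-c3ccc(OCc4ccccc4)c(OCc4ccccc4)c3)oc12)oc6cc(OCc7ccccc7)cc(OCc7ccccc7)c56 | intermediate
17 | (1aR,6bR)-1a-Ar-4,6-bis(benzyloxy)-6b-(triethylsilyloxy)-1a,6b-dihydro-1H-cyclopropa[b]benzofuran | CC[Si](CC)(CC)O[C@@]56C[C@]5(c1ccc(OCc2ccccc2)c(OCc2ccccc2)c1-c1c(OCc2ccccc2)cc(OCc2ccccc2)c2c(=O)cc(-c3ccc(OCc4ccccc4)c(OCc4ccccc4)c3)oc12)Oc5cc(OCc7ccccc7)cc(OCc7ccccc7)c56 | intermediate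
18 | (1aR,6bR)-1a-Ar-4,6-bis(benzyloxy)-1a,6b-dihydro-1H-cyclopropa[b]benzofuran-6b-ol | O[C@@]56C[C@]5(c1ccc(OCc2ccccc2)c(OCc2ccccc2)c1-c1c(OCc2ccccc2)cc(OCc2ccccc2)c2c(=O)cc(-c3ccc(OCc4ccccc4)c(OCc4ccccc4)c3)oc12)Oc5cc(OCc7ccccc7)cc(OCc7ccccc7)c56 | intermediate
19 | (2S)-2-Ar-5,7-bis(benzyloxy)chroman-4-one | O=C5C[C@@H](c1ccc(OCc2ccccc2)c(OCc2ccccc2)c1-c1c(OCc2ccccc2)cc(OCc2ccccc2)c2c(=O)cc(-c3ccc(OCc4ccccc4)c(OCc4ccccc4)c3)oc12)Oc6cc(OCc7ccccc7)cc(OCc7ccccc7)c65 | intermediate
20 | (2S)-2-{3,4-dihydroxy-2-[5,7-dihydroxy-2-(3,4-dihydroxyphenyl)-4-oxo-4H-chromen-8-yl]phenyl}-5,7-dihydroxychroman-4-one | O=C1C[C@@H](c2ccc(O)c(O)c2-c2c(O)cc(O)c3c(=O)cc(-c4ccc(O)c(O)c4)oc23)Oc2cc(O)cc(O)c21 | target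

**Count**

Total steps: 12. Longest linear sequence: 10 steps (steps 1–3 and 6–12, from luteolin).

**Steps most likely to fail**

1. Step 11 (proposed new method). The exocyclic C6b–C1 bond may cleave instead of the internal one, or configuration may be lost through a benzylic carbanion that lives long enough to invert or through base-induced opening of the flavanone to the chalcone. The fallback uses known chemistry, sets out from 8 and comes back at 19. Aldehyde 8 is condensed with commercial 1-[2-hydroxy-4,6-bis(benzyloxy)phenyl]ethanone (Ba(OH)2, MeOH/THF, 40 °C; Claisen–Schmidt) to the 2'-hydroxychalcone F1. F1 is cyclised by oxa-Michael addition (NaOAc, EtOH, reflux) to the racemic octa-O-benzyl flavanone F2. Preparative chromatography on an amylose tris(3,5-dimethylphenylcarbamate) phase should deliver 19. The (2R)-enantiomer F3 is returned to the NaOAc equilibration and separated again.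

2. Step 10. Methylene transfer to the tetrasubstituted, doubly flanked enol ether may be slow, and the many ether and carbonyl oxygens may compete with the dipeptide for zinc, giving poor facial discrimination. The fallback sets out from 15 and comes back at 18. Ketone 15 is esterified on its enol oxygen with (S)-2-methoxy-2-phenylacetic acid (DCC, DMAP, CH2Cl2) to the enol ester F4. F4 is cyclopropanated without a chiral ligand (Et2Zn, CF3CO2H, CH2I2, CH2Cl2, 0 °C), and the diastereomeric cyclopropyl esters are separated on silica to give the (1aR,6bR)-cyclopropyl ester F5. Methanolysis of F5 (K2CO3, MeOH, 0 °C) releases the alkoxide of 18, which should open to 19 as in step 11.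

3. Step 6. Protodeboronation of the doubly ortho-oxygenated boronate 4 may outrun transmetalation to the hindered arylpalladium species. The fallback exchanges the roles of the partners, sets out from 7 and 3 and comes back at 8. Bromide 7 is borylated (B2pin2, PdCl2(dppf), KOAc, dioxane, 90 °C) to 3,4-bis(benzyloxy)-2-(4,4,5,5-tetramethyl-1,3,2-dioxaborolan-2-yl)benzaldehyde F6, in which boron sits next to the stabilising formyl group. F6 is coupled with iodide 3 (Pd(OAc)2, SPhos, K3PO4, toluene/H2O, 100 °C) to give 8.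

**Further compounds**

F1 | step 11 | (E)-1-[2-hydroxy-4,6-bis(benzyloxy)phenyl]-3-Ar-prop-2-en-1-one | O=C(/C=C/c1ccc(OCc2ccccc2)c(OCc2ccccc2)c1-c1c(OCc2ccccc2)cc(OCc2ccccc2)c2c(=O)cc(-c3ccc(OCc4ccccc4)c(OCc4ccccc4)c3)oc12)c5c(O)cc(OCc6ccccc6)cc5OCc6ccccc6
F2 | step 11 | (2RS)-2-Ar-5,7-bis(benzyloxy)chroman-4-one | O=C5CC(c1ccc(OCc2ccccc2)c(OCc2ccccc2)c1-c1c(OCc2ccccc2)cc(OCc2ccccc2)c2c(=O)cc(-c3ccc(OCc4ccccc4)c(OCc4ccccc4)c3)oc12)Oc6cc(OCc7ccccc7)cc(OCc7ccccc7)c65
F3 | step 11 | (2R)-2-Ar-5,7-bis(benzyloxy)chroman-4-one | O=C5C[C@H](c1ccc(OCc2ccccc2)c(OCc2ccccc2)c1-c1c(OCc2ccccc2)cc(OCc2ccccc2)c2c(=O)cc(-c3ccc(OCc4ccccc4)c(OCc4ccccc4)c3)oc12)Oc6cc(OCc7ccccc7)cc(OCc7ccccc7)c65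
F4 | step 10 | 2-Ar-4,6-bis(benzyloxy)benzofuran-3-yl (S)-2-methoxy-2-phenylacetate | CO[C@H](C(=O)Oc5c(-c1ccc(OCc2ccccc2)c(OCc2ccccc2)c1-c1c(OCc2ccccc2)cc(OCc2ccccc2)c2c(=O)cc(-c3ccc(OCc4ccccc4)c(OCc4ccccc4)c3)oc12)oc6cc(OCc7ccccc7)cc(OCc7ccccc7)c56)c8ccccc8
F5 | step 10 | (1aR,6bR)-1a-Ar-4,6-bis(benzyloxy)-1a,6b-dihydro-1H-cyclopropa[b]benzofuran-6b-yl (S)-2-methoxy-2-phenylacetate | CO[C@H](C(=O)O[C@@]56C[C@]5(c1ccc(OCc2ccccc2)c(OCc2ccccc2)c1-c1c(OCc2ccccc2)cc(OCc2ccccc2)c2c(=O)cc(-c3ccc(OCc4ccccc4)c(OCc4ccccc4)c3)oc12)Oc5cc(OCc7ccccc7)cc(OCc7ccccc7)c56)c8ccccc8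
F6 | step 6 | 3,4-bis(benzyloxy)-2-(4,4,5,5-tetramethyl-1,3,2-dioxaborolan-2-yl)benzaldehyde | O=Cc1ccc(OCc2ccccc2)c(OCc2ccccc2)c1B1OC(C)(C)C(C)(C)O1
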